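## The problem

Compound 26 is a 3,6-disubstituted indole in which N1 and C2 both keep their hydrogen atoms. C3 of the pyrrole ring carries a stereogenic methine (Cα, S) that holds a CH2O–oleoyl arm and a tertiary carbinol, and C6 of the benzene ring carries a CH2 group bound to a (2R)-3,3-dimethyloxirane. The two stereocentres lie seven bonds apart across the flat bicyclic core, so neither can steer the other; each must come from a reagent or from the chiral pool. The trisubstituted epoxide does not tolerate acid, the (9Z)-alkene and the ester of the oleate do not tolerate ozone, organometallic reagents or hot fluoride, and the electron-rich indole limits the choice of oxidants. The acyl group therefore has to enter last and the epoxide shortly before it. Cα is flanked by two oxygenated carbons, and whenever it sits α to a carbonyl group it can epimerise or lose a β-oxygen substituent. The feature that opens the route is C2: it is a bare CH between N1 and C3, and removing this one carbon leaves a 2-aminoaryl ketone whose carbonyl carbon is C3 and whose α-carbon is Cα. The pyrrole ring can thus be closed last by inserting a single carbon between the ketone carbon and the aniline nitrogen.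

## Retrosynthesis

The ester C(=O)–O bond of 26 is cut first, giving diol 24 and oleic acid 25. Carrying the oleate any earlier would expose its alkene and ester to ozone, magnesium and lithium reagents and fluoride. The cut removes eighteen carbons, and the forward reaction only has to acylate a primary hydroxyl in the presence of a tertiary one and an indole N–H under nearly neutral conditions.

In 24 the epoxide C–O bond at the CH carbon and all protecting groups are removed together, leading back to mesylate 22. An (S)-sulfonate next to a masked tertiary alkoxide closes to the (R)-epoxide by inversion, so the epoxide exists only in the last two steps. Asymmetric epoxidation of a prenyl group would put an oxidant on the indole and would rest on catalyst control. The forward step asks for clean back-side displacement and for sulfonamide cleavage under conditions the epoxide survives.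

Mesylate 22 comes from alcohol 21, and 21 is cut at the C6–CH2 bond into bromoindole 15 and epoxide 19. A reductive coupling of the two electrophiles needs no organometallic derivative of the N-sulfonylindole and attacks the epoxide at its terminal carbon, so the carbinol carbon keeps the configuration of 19. Epoxide 19 is two steps from methyl (2S)-oxirane-2-carboxylate 16 through alcohol 18. This cut halves the problem: 15 holds Cα, 19 holds the second stereocentre.

Bromoindole 15 is opened at C2–C3 and C2–N1 to ketone 11 and trimethylsilyldiazomethane 12. A Fischer closure would give 4- and 6-bromo isomers and needs acid, and alkylation of a preformed indole at C3 offers no dependable control of Cα. In 11 the chain, with its stereocentre, is already attached to the carbon that becomes C3, and only one carbon has to be added. The forward reaction must add to a hindered ketone faster than it enolises it, and the carbene must be caught by nitrogen faster than it rearranges.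

Ketone 11 is taken back through alcohol 10 to aldehyde 6 and sulfonanilide 8, cutting the C3–C3a bond. Iodine–magnesium exchange on 8, which is made from 5-bromo-2-iodoaniline 7, distinguishes iodine from bromine, and the bromine is kept as the handle for C6. The arene and the chain are thereby separated into two small pieces.

Aldehyde 6 comes from alkene 4 by ozonolysis, 4 from diol 3, and 3 from epoxide 2 by cutting the Cα–vinyl bond; 2 is the Sharpless epoxide of prenol 1. All five carbons of the C3 side chain come from 1 and the vinyl group is a masked formyl group. The diol is protected as a cyclic di-tert-butylsilylene for four reasons: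
- one step covers both hydroxyls;
- the ring keeps both C–O bonds out of alignment with any neighbouring enol or enolate;
- it leaves the carbonyl less crowded than two separate silyl ethers would;
- fluoride removes it at the end without touching the epoxide.

## Roads not taken

Alternative 1: The Cα–C(CH3)2 bond is cut. The diazo ester A1 would insert its carbenoid carbon into the methine C–H of its own isopropyl group under Rh2(DOSP)4 of the appropriate handedness, giving β-lactone A2 with Cα set by the catalyst.
- Merits: the indole is bought rather than built, one step creates both the stereocentre and the tertiary carbinol carbon, and hydride reduction of A2 would reveal the primary and tertiary hydroxyls already differentiated. The sequence to the stage of 15 would be three or four steps shorter and would avoid ozone and magnesium reagents.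
- Weak points: closing a four-membered ring by insertion into the ester alkoxy group is the less favoured mode for donor/acceptor carbenoids and competes with carbene dimerisation and attack on the indole nucleus. The indol-3-yl donor is hindered and electron-rich, a class for which induction by this catalyst is not assured. A2 also has an acidic Cα–H between carbonyl and indole and can lose CO2 on warming.
- Comparison: this road is better in step count and in being catalytic in chirality. The chosen plan sets against it a stereocentre made by a Sharpless epoxidation and a stereospecific SN2 opening, two reactions whose sense does not depend on the heterocycle, and a ring closure with direct precedent in its substrate class.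

Alternative 2: N1–C2 and C3–C3a are cut. Aniline 7 and the lactol A3 would be joined with Pd(OAc)2 and DABCO in DMF, condensation forming N1–C2 and intramolecular arylation forming C3–C3a, to give indole A4 with its CH2OH arm set free.
- Merits: the arene and the chain meet in the ring-forming step, no nitrogen protecting group or redox adjustment is needed, and the stereocentre of A3 lies β to the aldehyde carbon and cannot epimerise by enolisation. That last point is a real advantage over 6 and 11.
- Weak points: A3 has no cheap chiral-pool source and needs an asymmetric synthesis of its own, which returns most of the steps saved. The lactol is mostly closed and the haloaniline is a poor nucleophile, so the condensation needs heat, and there the C–Br bond begins to compete for zerovalent palladium. The free primary hydroxyl of A4 would be mesylated before the secondary one later on, so it must either be protected or acylated early, which sends the oleate through the coupling and the fluoride step.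
- Comparison: this road is more convergent and avoids the diazo reagent. The chosen plan sets against it a two-step access to the whole C3 chain from prenol, a ring closure run between −78 °C and room temperature that cannot touch the bromide, and an N-sulfonyl group that shields the indole until the end.

Alternative 3: N1–C2 is cut. The nitrostyrene A6, whose benzene ring and C6 side chain come from L-tyrosine A5, would be deoxygenated with CO under Pd(OAc)2 and 1,10-phenanthroline so that nitrogen bonds to the terminal alkene carbon, giving indole A7.
- Merits: the C6 stereocentre comes from an amino acid, the phenol oxygen serves both to direct nitration and as the coupling handle, the indole is formed with a free N–H under neutral conditions, and neither halogen–metal exchange nor a reductive epoxide coupling is needed.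
- Weak points: the alkene partner, a 1,1-disubstituted alkenyl metal carrying Cα, must be made enantiopure and coupled next to a nitro group. The Cα–H of A6 is allylic to a styrene and could be lost by double-bond migration at the temperature of the carbonylative reduction. The acetonide of A7 must be removed with acid in the presence of the indole and two silyl ethers before a selective mesylation, so the endgame is longer and the route is the longest of the four.
- Comparison: this road is equal in closing the pyrrole ring late and better in needing no nitrogen protecting group. The chosen plan sets against it a shorter sequence, a stereocentre that never sits next to an isomerisable alkene, and a C6 stereocentre that is likewise taken from the chiral pool.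

Key step: step 8

Assumption: commercial oleic acid is taken as the pure (9Z) isomer and methyl (2S)-oxirane-2-carboxylate as a commercial chiral-pool ester, so neither the alkene geometry nor the epoxide configuration of 19 has to be created in the route.

## Steps

Step 1
Reactants: 1 prenol (3-methylbut-2-en-1-ol)
Product: 2 [(2R)-3,3-dimethyloxiran-2-yl]methanol
Conditions: Ti(OiPr)4 (5 mol%), D-(−)-diethyl tartrate (6 mol%), t-BuOOH (2 equiv), 4 Å molecular sieves, CH2Cl2, −20 °C
Reagents that add atoms: tert-butyl hydroperoxide, CC(C)(C)OO
Why: Katsuki–Sharpless asymmetric epoxidation of a primary allylic alcohol; with the D-(−)-tartrate the titanium-bound peroxide should reach the face that gives (R) at C2, the mirror image of the sense known for geraniol-type alcohols with L-(+)-tartrate.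

Step 2
Reactants: 2 [(2R)-3,3-dimethyloxiran-2-yl]methanol
Product: 3 (2S)-2-ethenyl-3-methylbutane-1,3-diol
Conditions: CH2=CHMgBr (4 equiv), CuI (20 mol%), THF, −40 → −10 °C; aq. NH4Cl
Reagents that add atoms: vinylmagnesium bromide, C=C[Mg]Br
Why: Copper-catalysed SN2 opening of a 2,3-epoxy alcohol; C3 is fully substituted, so the vinylcopper species should attack C2 with inversion, turning the (R)-epoxide carbon into the (S)-methine that becomes Cα and installing the vinyl group as a masked formyl group.

Step 3
Reactants: 3 (2S)-2-ethenyl-3-methylbutane-1,3-diol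
Product: 4 (5S)-2,2-di-tert-butyl-5-ethenyl-4,4-dimethyl-1,3,2-dioxasilinane
Conditions: t-Bu2Si(OTf)2, 2,6-lutidine, CH2Cl2, 0 °C → rt
Reagents that add atoms: di-tert-butylsilyl bis(trifluoromethanesulfonate), CC(C)(C)[Si](OS(=O)(=O)C(F)(F)F)(OS(=O)(=O)C(F)(F)F)C(C)(C)C
Why: Cyclic silylene protection of a 1,3-diol; the bis-triflate is reactive enough for the tertiary hydroxyl, one step covers both oxygens, and the six-membered ring later keeps both C–O bonds out of alignment with a carbonyl or enolate π-system at the neighbouring carbon.

Step 4
Reactants: 4 (5S)-2,2-di-tert-butyl-5-ethenyl-4,4-dimethyl-1,3,2-dioxasilinane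
Product: 6 (5S)-2,2-di-tert-butyl-4,4-dimethyl-1,3,2-dioxasilinane-5-carbaldehyde, via secondary ozonide 5 (not isolated)
Conditions: O3, CH2Cl2, −78 °C; then PPh3, −78 °C → rt; used crude
Reagents that add atoms: ozone, [O-][O+]=O
Why: Ozonolysis of a terminal alkene with reductive work-up; the neutral phosphine reduction and immediate use of the aldehyde should leave the α-stereocentre intact.

Step 5
Reactants: 7 5-bromo-2-iodoaniline
Product: 8 N-(5-bromo-2-iodophenyl)-4-methylbenzenesulfonamide
Conditions: TsCl, pyridine, CH2Cl2, 0 °C → rt
Reagents that add atoms: 4-methylbenzenesulfonyl chloride, Cc1ccc(cc1)S(=O)(=O)Cl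
Why: Standard sulfonylation of an aniline; the ortho iodine slows a second sulfonylation, and the remaining N–H is the nitrogen nucleophile of the key step.

Step 6
Reactants: 8 N-(5-bromo-2-iodophenyl)-4-methylbenzenesulfonamide; 6 (5S)-2,2-di-tert-butyl-4,4-dimethyl-1,3,2-dioxasilinane-5-carbaldehyde
Product: 10 N-(5-bromo-2-{[(5R)-2,2-di-tert-butyl-4,4-dimethyl-1,3,2-dioxasilinan-5-yl](hydroxy)methyl}phenyl)-4-methylbenzenesulfonamide as both carbinol epimers, via aryl Grignard reagent 9 (not isolated)
Conditions: 8 (1.3 equiv), i-PrMgCl·LiCl (2.7 equiv), THF, −20 °C; then 6, −40 → 0 °C; aq. NH4Cl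
Reagents that add atoms: none
Why: Iodine–magnesium exchange on the N-magnesiated sulfonanilide is far faster at C–I than at C–Br, and the aryl Grignard reagent should add to the aldehyde at low temperature before it can enolise it; the new carbinol centre is left uncontrolled because step 7 removes it (the ring carbon is unchanged in space and is (5R) here only through a change of priorities).

Step 7
Reactants: 10 N-(5-bromo-2-{[(5R)-2,2-di-tert-butyl-4,4-dimethyl-1,3,2-dioxasilinan-5-yl](hydroxy)methyl}phenyl)-4-methylbenzenesulfonamide
Product: 11 N-{5-bromo-2-[(5S)-2,2-di-tert-butyl-4,4-dimethyl-1,3,2-dioxasilinane-5-carbonyl]phenyl}-4-methylbenzenesulfonamide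
Conditions: Dess–Martin periodinane, NaHCO3, CH2Cl2, 0 °C → rt
Reagents that add atoms: none
Why: Dess–Martin oxidation of a secondary benzylic alcohol under buffered, non-enolising conditions; both epimers of 10 converge on one ketone and Cα is not touched.

Step 8
Reactants: 11 N-{5-bromo-2-[(5S)-2,2-di-tert-butyl-4,4-dimethyl-1,3,2-dioxasilinane-5-carbonyl]phenyl}-4-methylbenzenesulfonamide; 12 trimethylsilyldiazomethane
Product: 15 6-bromo-3-[(5S)-2,2-di-tert-butyl-4,4-dimethyl-1,3,2-dioxasilinan-5-yl]-1-(4-methylbenzenesulfonyl)-1H-indole, via alkylidene carbene lithium sulfonamide 13 (not isolated), via 2-lithioindole 14 (not isolated)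
Conditions: 12 (2.5 equiv), n-BuLi (2.4 equiv), THF, −78 °C, 30 min; then 11 in THF, −78 °C → rt; aq. NH4Cl
Reagents that add atoms: none
Why: The first equivalent of lithium trimethylsilyldiazomethanide removes the sulfonamide proton and the second adds to the ketone carbonyl at −78 °C; on warming, Peterson-type loss of lithium trimethylsilanolate and then of N2 unveils the alkylidene carbene 13, whose carbene carbon is the future C2 and whose alkylidene carbon is C3. The lithium sulfonamide nitrogen, held ortho on the aryl group geminal to the carbene, adds its lone pair to the vacant in-plane orbital of the carbene carbon, a formal 1,5 N–H insertion in which C2–N1 forms after C2=C3 and the five-membered pyrrole ring (N1, C2, C3, C3a, C7a) closes with the new double bond inside the ring; the resulting 2-lithioindole 14 is protonated on quench at the latest. The closest known reaction type is the conversion of 2-(sulfonylamino)aryl ketones into 3-substituted N-sulfonylindoles with this same lithium reagent, an intramolecular trapping of the carbene of the Colvin homologation. No stereocentre is created; Cα should be kept because carbonyl addition at −78 °C outruns enolisation, and the enolate would be a strained tetrasubstituted exocyclic alkene whose ring C–O bonds are held out of alignment with it, so neither epimerisation nor β-elimination is well set up. The step needs capture by nitrogen to beat the 1,2-aryl shift to an alkyne, 1,5 C–H insertion and insertion into an O–Si bond. The anionic nitrogen five atoms from the carbene secures the first; the only C–H bonds in a 1,5 relationship are those of the two methyl groups, the least reactive kind; and the cyclic silylene ties the ether oxygens into a ring from which ylide formation and silyl shift would have to give a bridged bicycle. The aryl bromide is safe provided the slight excess of 12 has consumed all n-BuLi before 11 is added.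

Step 9
Reactants: 16 methyl (2S)-oxirane-2-carboxylate
Product: 18 2-[(2S)-oxiran-2-yl]propan-2-ol, via oxiranyl methyl ketone 17 (not isolated)
Conditions: MeMgCl (2.2 equiv), THF, −78 → −30 °C; aq. NH4Cl
Reagents that add atoms: methylmagnesium chloride, C[Mg]Cl
Why: Double Grignard addition to an ester; at low temperature the carbonyl group should be attacked much faster than the epoxide, and no bond to the stereocentre is broken.

Step 10
Reactants: 18 2-[(2S)-oxiran-2-yl]propan-2-ol
Product: 19 triethyl({2-[(2S)-oxiran-2-yl]propan-2-yl}oxy)silane
Conditions: Et3SiOTf, 2,6-lutidine, CH2Cl2, −78 °C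
Reagents that add atoms: triethylsilyl trifluoromethanesulfonate, CC[Si](CC)(CC)OS(=O)(=O)C(F)(F)F
Why: Silylation of a tertiary alcohol with a silyl triflate and a hindered base; the triethylsilyl ether makes the fragment non-volatile and masks the oxygen nucleophile that fluoride releases in step 13.

Step 11
Reactants: 15 6-bromo-3-[(5S)-2,2-di-tert-butyl-4,4-dimethyl-1,3,2-dioxasilinan-5-yl]-1-(4-methylbenzenesulfonyl)-1H-indole; 19 triethyl({2-[(2S)-oxiran-2-yl]propan-2-yl}oxy)silane
Product: 21 (2S)-1-{3-[(5S)-2,2-di-tert-butyl-4,4-dimethyl-1,3,2-dioxasilinan-5-yl]-1-(4-methylbenzenesulfonyl)-1H-indol-6-yl}-3-methyl-3-[(triethylsilyl)oxy]butan-2-ol, via iodohydrin 20 (not isolated)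
Conditions: 19 (1.5 equiv), NiBr2·glyme (10 mol%), 2,2'-bipyridine (10 mol%), NaI (25 mol%), Et3N·HCl (1 equiv), Zn (2 equiv), DMPU, rt
Reagents that add atoms: none
Why: Nickel-catalysed reductive cross-electrophile coupling of an aryl bromide with a terminal epoxide under iodide co-catalysis; iodide opens the epoxide at the unhindered CH2, the primary alkyl iodide 20 is then joined to the arylnickel species formed from 15, and the carbinol carbon keeps the (S) configuration of 19 because none of its bonds is broken.

Step 12
Reactants: 21 (2S)-1-{3-[(5S)-2,2-di-tert-butyl-4,4-dimethyl-1,3,2-dioxasilinan-5-yl]-1-(4-methylbenzenesulfonyl)-1H-indol-6-yl}-3-methyl-3-[(triethylsilyl)oxy]butan-2-ol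
Product: 22 (2S)-1-{3-[(5S)-2,2-di-tert-butyl-4,4-dimethyl-1,3,2-dioxasilinan-5-yl]-1-(4-methylbenzenesulfonyl)-1H-indol-6-yl}-3-methyl-3-[(triethylsilyl)oxy]butan-2-yl methanesulfonate
Conditions: MsCl, Et3N, CH2Cl2, 0 °C
Reagents that add atoms: methanesulfonyl chloride, CS(=O)(=O)Cl
Why: Mesylation by way of sulfene copes with the hindered secondary alcohol, which is the only free hydroxyl in 21; the C–O bond is not broken, so the (S) configuration is retained.

Step 13
Reactants: 22 (2S)-1-{3-[(5S)-2,2-di-tert-butyl-4,4-dimethyl-1,3,2-dioxasilinan-5-yl]-1-(4-methylbenzenesulfonyl)-1H-indol-6-yl}-3-methyl-3-[(triethylsilyl)oxy]butan-2-yl methanesulfonate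
Product: 24 (2S)-2-(6-{[(2R)-3,3-dimethyloxiran-2-yl]methyl}-1H-indol-3-yl)-3-methylbutane-1,3-diol, via N-tosyl epoxy diol 23 (not isolated)
Conditions: Bu4NF (6 equiv), THF, 0 °C → rt; then 65 °C
Reagents that add atoms: none
Why: Fluoride cleaves the triethylsilyl ether and the silylene; the freed tertiary alkoxide displaces the neighbouring mesylate from the back (3-exo-tet), turning the (S)-carbinol carbon into the (R)-epoxide carbon, and continued heating with fluoride removes the N-sulfonyl group, a known cleavage for N-sulfonylindoles.

Step 14
Reactants: 24 (2S)-2-(6-{[(2R)-3,3-dimethyloxiran-2-yl]methyl}-1H-indol-3-yl)-3-methylbutane-1,3-diol; 25 oleic acid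
Product: 26 (2S)-2-(6-{[(2R)-3,3-dimethyloxiran-2-yl]methyl}-1H-indol-3-yl)-3-hydroxy-3-methylbutyl (9Z)-octadec-9-enoate
Conditions: 25 (1.1 equiv), EDC·HCl, DMAP (20 mol%), CH2Cl2, 0 °C → rt
Reagents that add atoms: none
Why: Steglich-type carbodiimide esterification; the primary hydroxyl should be acylated in preference to the tertiary hydroxyl and the indole N–H, and the nearly neutral medium spares the epoxide and the (Z)-alkene.

## Compound list

1 | prenol (3-methylbut-2-en-1-ol) | CC(C)=CCO | starting material
2 | [(2R)-3,3-dimethyloxiran-2-yl]methanol | OC[C@H]1OC1(C)C | intermediate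
3 | (2S)-2-ethenyl-3-methylbutane-1,3-diol | C=C[C@@H](CO)C(C)(C)O | intermediate
4 | (5S)-2,2-di-tert-butyl-5-ethenyl-4,4-dimethyl-1,3,2-dioxasilinane | C=C[C@H]1CO[Si](C(C)(C)C)(C(C)(C)C)OC1(C)C | intermediate
5 | 3-[(5S)-2,2-di-tert-butyl-4,4-dimethyl-1,3,2-dioxasilinan-5-yl]-1,2,4-trioxolane (secondary ozonide, either configuration at the trioxolane carbon) | O1OC([C@H]2CO[Si](C(C)(C)C)(C(C)(C)C)OC2(C)C)OC1 | intermediate (not isolated)
6 | (5S)-2,2-di-tert-butyl-4,4-dimethyl-1,3,2-dioxasilinane-5-carbaldehyde | O=C[C@H]1CO[Si](C(C)(C)C)(C(C)(C)C)OC1(C)C | intermediate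
7 | 5-bromo-2-iodoaniline | Nc1cc(Br)ccc1I | starting material
8 | N-(5-bromo-2-iodophenyl)-4-methylbenzenesulfonamide | Cc1ccc(cc1)S(=O)(=O)Nc1cc(Br)ccc1I | intermediate
9 | aryl Grignard reagent: N,2-bis(chloromagnesio) derivative of N-(5-bromophenyl)-4-methylbenzenesulfonamide | Cc1ccc(cc1)S(=O)(=O)N([Mg]Cl)c1cc(Br)ccc1[Mg]Cl | intermediate (not isolated)
10 | N-(5-bromo-2-{[(5R)-2,2-di-tert-butyl-4,4-dimethyl-1,3,2-dioxasilinan-5-yl](hydroxy)methyl}phenyl)-4-methylbenzenesulfonamide, both carbinol epimers | Cc1ccc(cc1)S(=O)(=O)Nc1cc(Br)ccc1C(O)[C@H]1CO[Si](C(C)(C)C)(C(C)(C)C)OC1(C)C | intermediate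
11 | N-{5-bromo-2-[(5S)-2,2-di-tert-butyl-4,4-dimethyl-1,3,2-dioxasilinane-5-carbonyl]phenyl}-4-methylbenzenesulfonamide | Cc1ccc(cc1)S(=O)(=O)Nc1cc(Br)ccc1C(=O)[C@H]1CO[Si](C(C)(C)C)(C(C)(C)C)OC1(C)C | intermediate
12 | trimethylsilyldiazomethane | C[Si](C)(C)C=[N+]=[N-] | starting material
13 | alkylidene carbene, N-lithium salt: 11 with the C=O oxygen replaced by a terminal divalent carbon (C=C:) and N–H replaced by N–Li, (5S) | Cc1ccc(cc1)S(=O)(=O)N([Li])c1cc(Br)ccc1C(=[C])[C@H]1CO[Si](C(C)(C)C)(C(C)(C)C)OC1(C)C | intermediate (not isolated)
14 | 6-bromo-3-[(5S)-2,2-di-tert-butyl-4,4-dimethyl-1,3,2-dioxasilinan-5-yl]-2-lithio-1-(4-methylbenzenesulfonyl)-1H-indole | Cc1ccc(cc1)S(=O)(=O)n1c([Li])c([C@H]2CO[Si](C(C)(C)C)(C(C)(C)C)OC2(C)C)c2ccc(Br)cc21 | intermediate (not isolated)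
15 | 6-bromo-3-[(5S)-2,2-di-tert-butyl-4,4-dimethyl-1,3,2-dioxasilinan-5-yl]-1-(4-methylbenzenesulfonyl)-1H-indole | Cc1ccc(cc1)S(=O)(=O)n1cc([C@H]2CO[Si](C(C)(C)C)(C(C)(C)C)OC2(C)C)c2ccc(Br)cc21 | intermediate
16 | methyl (2S)-oxirane-2-carboxylate | COC(=O)[C@@H]1CO1 | starting material
17 | 1-[(2S)-oxiran-2-yl]ethan-1-one | CC(=O)[C@@H]1CO1 | intermediate (not isolated)
18 | 2-[(2S)-oxiran-2-yl]propan-2-ol | CC(C)(O)[C@@H]1CO1 | intermediate
19 | triethyl({2-[(2S)-oxiran-2-yl]propan-2-yl}oxy)silane | CC[Si](CC)(CC)OC(C)(C)[C@@H]1CO1 | intermediate
20 | (2R)-1-iodo-3-methyl-3-[(triethylsilyl)oxy]butan-2-ol | CC[Si](CC)(CC)OC(C)(C)[C@@H](O)CI | intermediate (not isolated)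
21 | (2S)-1-{3-[(5S)-2,2-di-tert-butyl-4,4-dimethyl-1,3,2-dioxasilinan-5-yl]-1-(4-methylbenzenesulfonyl)-1H-indol-6-yl}-3-methyl-3-[(triethylsilyl)oxy]butan-2-ol | Cc1ccc(cc1)S(=O)(=O)n1cc([C@H]2CO[Si](C(C)(C)C)(C(C)(C)C)OC2(C)C)c2ccc(C[C@H](O)C(C)(C)O[Si](CC)(CC)CC)cc21 | intermediate
22 | (2S)-1-{3-[(5S)-2,2-di-tert-butyl-4,4-dimethyl-1,3,2-dioxasilinan-5-yl]-1-(4-methylbenzenesulfonyl)-1H-indol-6-yl}-3-methyl-3-[(triethylsilyl)oxy]butan-2-yl methanesulfonate | Cc1ccc(cc1)S(=O)(=O)n1cc([C@H]2CO[Si](C(C)(C)C)(C(C)(C)C)OC2(C)C)c2ccc(C[C@H](OS(C)(=O)=O)C(C)(C)O[Si](CC)(CC)CC)cc21 | intermediate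
23 | (2S)-2-[6-{[(2R)-3,3-dimethyloxiran-2-yl]methyl}-1-(4-methylbenzenesulfonyl)-1H-indol-3-yl]-3-methylbutane-1,3-diol | Cc1ccc(cc1)S(=O)(=O)n1cc([C@@H](CO)C(C)(C)O)c2ccc(C[C@H]3OC3(C)C)cc21 | intermediate (not isolated)
24 | (2S)-2-(6-{[(2R)-3,3-dimethyloxiran-2-yl]methyl}-1H-indol-3-yl)-3-methylbutane-1,3-diol | OC[C@H](c1c[nH]c2cc(C[C@H]3OC3(C)C)ccc12)C(C)(C)O | intermediate
25 | oleic acid, (9Z)-octadec-9-enoic acid | CCCCCCCC/C=C\CCCCCCCC(=O)O | starting material
26 | (2S)-2-(6-{[(2R)-3,3-dimethyloxiran-2-yl]methyl}-1H-indol-3-yl)-3-hydroxy-3-methylbutyl (9Z)-octadec-9-enoate | CCCCCCCC/C=C\CCCCCCCC(=O)OC[C@H](c1c[nH]c2cc(C[C@H]3OC3(C)C)ccc12)C(C)(C)O | target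

## Step count and weak points

Total: 14 steps. Longest linear sequence: 11 steps from prenol 1 (steps 1, 2, 3, 4, 6, 7, 8, 11, 12, 13, 14); steps 5, 9 and 10 are side branches.

Step 8 (key step). Most likely failure: the basic lithium reagent enolises the hindered ketone in place of adding to it, which erodes the configuration at Cα, or the 1,2-aryl shift of the carbene to an alkyne runs ahead of capture by nitrogen. Fallback: set out from 11 and bring the carbon in without base. Takai–Lombardo methylenation (Zn, CH2Br2, TiCl4, THF/CH2Cl2) should give the styrene N-{5-bromo-2-[1-((5S)-2,2-di-tert-butyl-4,4-dimethyl-1,3,2-dioxasilinan-5-yl)ethenyl]phenyl}-4-methylbenzenesulfonamide F1. A Hegedus-type oxidative amination (Pd(OAc)2 cat., 1,4-benzoquinone, THF), in which divalent palladium activates the alkene toward the sulfonamide nitrogen, then forms N1–C2 and rejoins the route at 15.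

Step 6. Most likely failure: slow addition of the hindered aryl Grignard reagent, so that base-induced epimerisation or self-condensation of the aldehyde takes over, or incomplete iodine–magnesium exchange. Fallback: set out from 6. Pinnick oxidation (NaClO2, NaH2PO4, 2-methylbut-2-ene) gives (5S)-2,2-di-tert-butyl-4,4-dimethyl-1,3,2-dioxasilinane-5-carboxylic acid F2, and carbodiimide coupling with N,O-dimethylhydroxylamine gives the Weinreb amide (5S)-2,2-di-tert-butyl-N-methoxy-N,4,4-trimethyl-1,3,2-dioxasilinane-5-carboxamide F3. Acylation of 9 with F3, whose chelated adduct resists over-addition and α-deprotonation, comes back at 11 and makes step 7 unnecessary.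

Step 11. Most likely failure: reductive homocoupling or hydrodehalogenation of the aryl bromide outpaces capture of the hindered, β-oxygenated alkyl fragment, or the triethylsilyl group migrates from the tertiary to the new secondary oxygen. Fallback: set out from 15 and separate C–C bond formation from stereocontrol. Stille coupling with tributyl(3-methylbut-2-en-1-yl)stannane (Pd(PPh3)4, DMF, 90 °C) should give 3-[(5S)-2,2-di-tert-butyl-4,4-dimethyl-1,3,2-dioxasilinan-5-yl]-6-(3-methylbut-2-en-1-yl)-1-(4-methylbenzenesulfonyl)-1H-indole F4. Shi epoxidation (D-fructose-derived ketone, KHSO5, K2CO3 buffer, MeCN/dimethoxymethane/H2O, 0 °C) should then give 3-[(5S)-2,2-di-tert-butyl-4,4-dimethyl-1,3,2-dioxasilinan-5-yl]-6-{[(2R)-3,3-dimethyloxiran-2-yl]methyl}-1-(4-methylbenzenesulfonyl)-1H-indole F5, the (R) sense being the one expected from the spiro transition state. Bu4NF as in step 13 then comes back at 24, so steps 9 to 12 drop out. The price is that the epoxide configuration then rests on catalyst control.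

Step 13. Most likely failure: incomplete cleavage of the sulfonamide at temperatures the epoxide tolerates, or opening of the epoxide by fluoride or alkoxide on long heating. Fallback: set out from 22, treat with Bu4NF at room temperature only and isolate 23. The sulfonyl group is then removed reductively with Mg turnings in MeOH at room temperature, by electron transfer in place of nucleophilic attack at sulfur, which comes back at 24.

## Further compounds

F1 | step 8 | N-{5-bromo-2-[1-((5S)-2,2-di-tert-butyl-4,4-dimethyl-1,3,2-dioxasilinan-5-yl)ethenyl]phenyl}-4-methylbenzenesulfonamide | Cc1ccc(cc1)S(=O)(=O)Nc1cc(Br)ccc1C(=C)[C@H]1CO[Si](C(C)(C)C)(C(C)(C)C)OC1(C)C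
F2 | step 6 | (5S)-2,2-di-tert-butyl-4,4-dimethyl-1,3,2-dioxasilinane-5-carboxylic acid | OC(=O)[C@H]1CO[Si](C(C)(C)C)(C(C)(C)C)OC1(C)C
F3 | step 6 | (5S)-2,2-di-tert-butyl-N-methoxy-N,4,4-trimethyl-1,3,2-dioxasilinane-5-carboxamide | CON(C)C(=O)[C@H]1CO[Si](C(C)(C)C)(C(C)(C)C)OC1(C)C
F4 | step 11 | 3-[(5S)-2,2-di-tert-butyl-4,4-dimethyl-1,3,2-dioxasilinan-5-yl]-6-(3-methylbut-2-en-1-yl)-1-(4-methylbenzenesulfonyl)-1H-indole | Cc1ccc(cc1)S(=O)(=O)n1cc([C@H]2CO[Si](C(C)(C)C)(C(C)(C)C)OC2(C)C)c2ccc(CC=C(C)C)cc21
F5 | step 11 | 3-[(5S)-2,2-di-tert-butyl-4,4-dimethyl-1,3,2-dioxasilinan-5-yl]-6-{[(2R)-3,3-dimethyloxiran-2-yl]methyl}-1-(4-methylbenzenesulfonyl)-1H-indole | Cc1ccc(cc1)S(=O)(=O)n1cc([C@H]2CO[Si](C(C)(C)C)(C(C)(C)C)OC2(C)C)c2ccc(C[C@H]3OC3(C)C)cc21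
F0 | step 13 | none | none
A1 | alternative 1 | isopropyl 2-[6-bromo-1-(tert-butoxycarbonyl)-1H-indol-3-yl]-2-diazoacetate | CC(C)OC(=O)C(=[N+]=[N-])c1cn(C(=O)OC(C)(C)C)c2cc(Br)ccc12
A2 | alternative 1 | tert-butyl 6-bromo-3-[(3R)-2,2-dimethyl-4-oxooxetan-3-yl]-1H-indole-1-carboxylate | O=C1[C@H](c2cn(C(=O)OC(C)(C)C)c3cc(Br)ccc23)C(C)(C)O1
A3 | alternative 2 | (4S)-4-{2-[(triethylsilyl)oxy]propan-2-yl}oxolan-2-ol | OC1C[C@@H](CO1)C(C)(C)O[Si](CC)(CC)CC
A4 | alternative 2 | (2S)-2-(6-bromo-1H-indol-3-yl)-3-methyl-3-[(triethylsilyl)oxy]butan-1-ol | OC[C@H](c1c[nH]c2cc(Br)ccc12)C(C)(C)O[Si](CC)(CC)CC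
A5 | alternative 3 | L-tyrosine | N[C@@H](Cc1ccc(O)cc1)C(=O)O
A6 | alternative 3 | tert-butyl{[(2S)-3-methyl-2-[1-(2-nitro-4-{[(4S)-2,2,5,5-tetramethyl-1,3-dioxolan-4-yl]methyl}phenyl)ethenyl]-3-[(triethylsilyl)oxy]butyl]oxy}diphenylsilane | C=C([C@@H](CO[Si](c1ccccc1)(c1ccccc1)C(C)(C)C)C(C)(C)O[Si](CC)(CC)CC)c1ccc(C[C@@H]2OC(C)(C)OC2(C)C)cc1[N+](=O)[O-]
A7 | alternative 3 | tert-butyl{[(2S)-3-methyl-2-(6-{[(4S)-2,2,5,5-tetramethyl-1,3-dioxolan-4-yl]methyl}-1H-indol-3-yl)-3-[(triethylsilyl)oxy]butyl]oxy}diphenylsilane | CC(C)(C)[Si](c1ccccc1)(c1ccccc1)OC[C@H](c1c[nH]c2cc(C[C@@H]3OC(C)(C)OC3(C)C)ccc12)C(C)(C)O[Si](CC)(CC)CC
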